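**Retrosynthetic overview**
1. Target 15 ⇐ furfuryl acetate 13. The C12–OAc bond is made when acetate returns to furan C5 (acetoxy-Piancatelli rearrangement); the cyclopentenone, the only ring, closes in the same step, last in the route, and sets C8 and C12.
2. 13 ⇐ alkyne 12 (Z-alkene by Lindlar semihydrogenation).
3. 12 ⇐ furan 7 + allylic acetate 11 (E-selective cross-metathesis at C5=C6).
4. 7 ⇐ furfural 1 + allylmagnesium bromide 2 + 1-bromooct-2-yne 4.
5. 11 ⇐ methyl 4-oxobutanoate 8 + vinylmagnesium bromide 9; the C4–O stereocentre comes from lipase acetylation.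

Numbering used below is prostanoid numbering: C1 ester carbon, C4 acetoxy-bearing chain carbon, C8 ring CH, C9 ketone, C12 acetoxy-bearing ring carbon.
Assumption: the chiral acid in step 7 is taken to be the enantiomer that delivers the (8S,12R) ring, as found in a first screen.

**Route**

Step 1
Reactants: 1 furfural; 2 allylmagnesium bromide
Product: 3 1-(furan-2-yl)but-3-en-1-ol (racemic)
Conditions: Et2O, –78 → 0 °C; then H2O
Reagents that add atoms: none
Why: Grignard 1,2-addition of the allyl nucleophile to the aldehyde; the carbinol centre is racemic and is erased later when it ionises in step 7.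

Step 2
Reactants: 3 1-(furan-2-yl)but-3-en-1-ol; 4 1-bromooct-2-yne
Product: 7 1-[5-(oct-2-yn-1-yl)furan-2-yl]but-3-en-1-yl acetate (racemic), via dilithio alkoxide 5 (not isolated), via alkylated lithium alkoxide 6 (not isolated)
Conditions: n-BuLi (2.2 equiv), THF, –78 → 0 °C; 4 (1.1 equiv), –78 → 0 °C; then Ac2O (1.5 equiv), 0 °C → rt
Reagents that add atoms: acetic anhydride, CC(=O)OC(C)=O
Why: Dilithiation (alkoxide first, then the most acidic ring proton at C5 next to the furan oxygen), SN2 alkylation of the aryllithium by the primary propargylic bromide without copper (which would favour SN2' allene formation), and O-acylation of the remaining lithium alkoxide in the same flask.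

Step 3
Reactants: 8 methyl 4-oxobutanoate; 9 vinylmagnesium bromide
Product: 10 methyl 4-hydroxyhex-5-enoate (racemic)
Conditions: THF, –78 °C; then pH 7 buffer, cold work-up, used at once
Reagents that add atoms: none
Why: Chemoselective Grignard 1,2-addition to the aldehyde at –78 °C, where the methyl ester is untouched; the cold neutral quench limits lactonisation of the γ-hydroxy ester.

Step 4
Reactants: 10 methyl 4-hydroxyhex-5-enoate (racemic)
Product: 11 methyl (4S)-4-acetoxyhex-5-enoate
Conditions: Candida antarctica lipase B (immobilised), vinyl acetate (10 equiv), MTBE, 30 °C, to ca. 40% conversion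
Reagents that add atoms: vinyl acetate, C=COC(C)=O
Why: Lipase kinetic resolution by irreversible transesterification; with vinyl as the medium and the ester chain as the large substituent, Kazlauskas' rule predicts fast acylation of the (S)-alcohol, which sets C4, and the unreacted (R)-alcohol is removed by chromatography.

Step 5
Reactants: 7 1-[5-(oct-2-yn-1-yl)furan-2-yl]but-3-en-1-yl acetate; 11 methyl (4S)-4-acetoxyhex-5-enoate
Product: 12 methyl (4S,5E)-4,8-diacetoxy-8-[5-(oct-2-yn-1-yl)furan-2-yl]oct-5-enoate (both C8 epimers)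
Conditions: 11 (2 equiv), second-generation Hoveyda–Grubbs catalyst RuCl2(H2IMes)(=CH-C6H4-2-OiPr) (5 mol %), 1,4-benzoquinone (10 mol %), CH2Cl2, 40 °C
Reagents that add atoms: none
Why: Olefin cross-metathesis of a terminal homoallylic olefin with a secondary allylic acetate gives the favoured E-alkene; the alkyne cannot ring-close onto the carbene across the furan, intermolecular enyne metathesis of a dialkyl alkyne is slow, and C4 is untouched.

Step 6
Reactants: 12 methyl (4S,5E)-4,8-diacetoxy-8-[5-(oct-2-yn-1-yl)furan-2-yl]oct-5-enoate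
Product: 13 methyl (4S,5E)-4,8-diacetoxy-8-{5-[(2Z)-oct-2-en-1-yl]furan-2-yl}oct-5-enoate (both C8 epimers)
Conditions: H2 (1 atm), Lindlar catalyst (5% Pd on CaCO3 poisoned with Pb(OAc)2), quinoline, EtOAc, 0 °C → rt, stopped at 1 equiv H2
Reagents that add atoms: none
Why: Lindlar semihydrogenation adds H2 syn to the alkyne to give the Z-alkene, while the poisoned catalyst leaves the E-alkene, the furan and both acetates alone.

Step 7
Reactants: 13 methyl (4S,5E)-4,8-diacetoxy-8-{5-[(2Z)-oct-2-en-1-yl]furan-2-yl}oct-5-enoate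
Product: 15 methyl (4S,5E)-4-acetoxy-7-{(1S,5R)-5-acetoxy-5-[(2Z)-oct-2-en-1-yl]-2-oxocyclopent-3-en-1-yl}hept-5-enoate (target CNP0171642.2), via acetoxy-dihydrofuran 14 (not isolated)
Conditions: 3,3'-bis(2,4,6-triisopropylphenyl)-BINOL N-triflylphosphoramide (5 mol %) as the single enantiomer that gives 15, AcOH (20 mol %), 4 Å MS, toluene, 30 °C
Reagents that add atoms: none
Why: Proposed new method: an enantioselective acetoxy-Piancatelli rearrangement in which the chiral acid ionises either C8 epimer of the furfuryl acetate to one furfuryl cation paired with the chiral anion, acetic acid re-adds at the distal furan carbon C5 to form the C12–O bond (14), acid-assisted ring opening gives an acetoxy-hydroxy-pentadienyl cation, and conrotatory 4π electrocyclisation with the oxygen substituent outward places OAc trans to the C8 chain while the counter-anion sets the sense of rotation and so the (8S,12R) configuration; the closest known reactions are the racemic oxa-Piancatelli rearrangement with water and the chiral-phosphoric-acid-catalysed aza-Piancatelli rearrangement with anilines, and carboxylate has not been shown as the nucleophile.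

**Compound list**
1 | furfural (furan-2-carbaldehyde) | O=Cc1ccco1 | starting material
2 | allylmagnesium bromide | C=CC[Mg]Br | starting material
3 | 1-(furan-2-yl)but-3-en-1-ol (racemic) | C=CCC(O)c1ccco1 | intermediate
4 | 1-bromooct-2-yne | CCCCCC#CCBr | starting material
5 | lithium 1-(5-lithiofuran-2-yl)but-3-en-1-olate (racemic) | [Li]c1ccc(o1)C(CC=C)O[Li] | intermediate
6 | lithium 1-[5-(oct-2-yn-1-yl)furan-2-yl]but-3-en-1-olate (racemic) | CCCCCC#CCc1ccc(o1)C(CC=C)O[Li] | intermediate
7 | 1-[5-(oct-2-yn-1-yl)furan-2-yl]but-3-en-1-yl acetate (racemic) | CCCCCC#CCc1ccc(o1)C(CC=C)OC(C)=O | intermediate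
8 | methyl 4-oxobutanoate | COC(=O)CCC=O | starting material
9 | vinylmagnesium bromide | C=C[Mg]Br | starting material
10 | methyl 4-hydroxyhex-5-enoate (racemic) | C=CC(O)CCC(=O)OC | intermediate
11 | methyl (4S)-4-acetoxyhex-5-enoate | C=C[C@H](CCC(=O)OC)OC(C)=O | intermediate
12 | methyl (4S,5E)-4,8-diacetoxy-8-[5-(oct-2-yn-1-yl)furan-2-yl]oct-5-enoate (both C8 epimers) | CCCCCC#CCc1ccc(o1)C(OC(C)=O)C/C=C/[C@H](CCC(=O)OC)OC(C)=O | intermediate
13 | methyl (4S,5E)-4,8-diacetoxy-8-{5-[(2Z)-oct-2-en-1-yl]furan-2-yl}oct-5-enoate (both C8 epimers) | CCCCC/C=C\Cc1ccc(o1)C(OC(C)=O)C/C=C/[C@H](CCC(=O)OC)OC(C)=O | intermediate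
14 | methyl (4S,5E)-4-acetoxy-8-{5-acetoxy-5-[(2Z)-oct-2-en-1-yl]furan-2(5H)-ylidene}oct-5-enoate | CCCCC/C=C\CC1(OC(C)=O)C=CC(=CC/C=C/[C@H](CCC(=O)OC)OC(C)=O)O1 | intermediate
15 | methyl (4S,5E)-4-acetoxy-7-{(1S,5R)-5-acetoxy-5-[(2Z)-oct-2-en-1-yl]-2-oxocyclopent-3-en-1-yl}hept-5-enoate | CCCCC/C=C\C[C@@]1(OC(C)=O)C=CC(=O)[C@H]1C/C=C/[C@H](CCC(=O)OC)OC(C)=O | target

**Step count**
Total steps: 7. Longest linear sequence: 5 (steps 1, 2, 5, 6, 7).

**Three steps most likely to fail**

Step 7 (the proposed new rearrangement). Acetate may be too weak a donor to open the C5 adduct, the cation may instead lose a C7 proton to a furyl diene, or the catalyst may give poor enantiocontrol. The fallback sets out from 13 and comes back at 15, using the classical aqueous oxa-Piancatelli rearrangement. With Dy(OTf)3 (10 mol %) in MeCN/H2O at 80 °C the furfuryl acetate solvolyses to the same cation a carbinol gives, water adds at C5, and conrotatory closure gives the trans hydroxy enone without catalyst control, as a roughly 1:1 pair. These are methyl (4S,5E)-4-acetoxy-7-{(1S,5R)-5-hydroxy-5-[(2Z)-oct-2-en-1-yl]-2-oxocyclopent-3-en-1-yl}hept-5-enoate F1 and its ring diastereomer methyl (4S,5E)-4-acetoxy-7-{(1R,5S)-5-hydroxy-5-[(2Z)-oct-2-en-1-yl]-2-oxocyclopent-3-en-1-yl}hept-5-enoate F2. They are separated by preparative HPLC (chiral stationary phase if needed), and the tertiary alcohol of F1 is acetylated (Ac2O, DMAP, Et3N, CH2Cl2, rt) to give 15.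

Step 5 (cross-metathesis). The hindered allylic acetate may react slowly, the E/Z ratio may be modest, and the alkyne may interfere. The fallback sets out from 10 and 7 and comes back at 12; it moves the C4 stereocentre from the fragment to a reduction after coupling. Racemic 10 is oxidised (Dess–Martin periodinane, CH2Cl2) to methyl 4-oxohex-5-enoate F3. Cross-metathesis of 7 with F3 under the step 5 catalyst, where enone partners are reliably E-selective, gives methyl (5E)-8-acetoxy-8-[5-(oct-2-yn-1-yl)furan-2-yl]-4-oxooct-5-enoate F4. Corey–Bakshi–Shibata reduction ((R)-2-methyl-CBS-oxazaborolidine, catecholborane, toluene, –78 °C; alkenyl as the large group) gives methyl (4S,5E)-8-acetoxy-4-hydroxy-8-[5-(oct-2-yn-1-yl)furan-2-yl]oct-5-enoate F5. This is acetylated cold (Ac2O, pyridine, DMAP) before it can lactonise, giving 12; step 4 is then not needed.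

Step 2 (dianion propargylation). Lithiation may be incomplete, some SN2' allene may form, or the acidic furyl-propargyl CH2 of the product may quench the aryllithium. The fallback sets out from allylmagnesium bromide 2, together with two bought materials, 5-(chloromethyl)furan-2-carbaldehyde (ClCc1ccc(C=O)o1) and hept-1-yne (CCCCCC#C), and comes back at 7; it reverses the polarity of the furan–CH2–alkyne bond. Copper-catalysed sp–sp3 coupling (CuI 10 mol %, NaI, K2CO3, MeCN, rt) gives 5-(oct-2-yn-1-yl)furan-2-carbaldehyde F6. Addition of 2 (Et2O, –78 °C; then H2O) gives 1-[5-(oct-2-yn-1-yl)furan-2-yl]but-3-en-1-ol (racemic) F7. Acetylation (Ac2O, Et3N, DMAP, CH2Cl2) gives 7; this replaces steps 1 and 2.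

**Further compounds**
F1 | step 7 | methyl (4S,5E)-4-acetoxy-7-{(1S,5R)-5-hydroxy-5-[(2Z)-oct-2-en-1-yl]-2-oxocyclopent-3-en-1-yl}hept-5-enoate | CCCCC/C=C\C[C@@]1(O)C=CC(=O)[C@H]1C/C=C/[C@H](CCC(=O)OC)OC(C)=O
F2 | step 7 | methyl (4S,5E)-4-acetoxy-7-{(1R,5S)-5-hydroxy-5-[(2Z)-oct-2-en-1-yl]-2-oxocyclopent-3-en-1-yl}hept-5-enoate | CCCCC/C=C\C[C@]1(O)C=CC(=O)[C@@H]1C/C=C/[C@H](CCC(=O)OC)OC(C)=O
F3 | step 5 | methyl 4-oxohex-5-enoate | C=CC(=O)CCC(=O)OC
F4 | step 5 | methyl (5E)-8-acetoxy-8-[5-(oct-2-yn-1-yl)furan-2-yl]-4-oxooct-5-enoate | CCCCCC#CCc1ccc(o1)C(OC(C)=O)C/C=C/C(=O)CCC(=O)OC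
F5 | step 5 | methyl (4S,5E)-8-acetoxy-4-hydroxy-8-[5-(oct-2-yn-1-yl)furan-2-yl]oct-5-enoate | CCCCCC#CCc1ccc(o1)C(OC(C)=O)C/C=C/[C@@H](O)CCC(=O)OC
F6 | step 2 | 5-(oct-2-yn-1-yl)furan-2-carbaldehyde | CCCCCC#CCc1ccc(C=O)o1
F7 | step 2 | 1-[5-(oct-2-yn-1-yl)furan-2-yl]but-3-en-1-ol (racemic) | CCCCCC#CCc1ccc(o1)C(O)CC=C
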